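**Retrosynthetic overview**
- Feature: in ring C the enol-ether carbon C3 (OMe) sits next to the ketone carbon C4. C3–C4 is therefore the O-methyl enol of a 3,4-dione, one oxidation level above an acyloin, and can be made from two formyl carbons by polarity reversal.
- Endgame: the 8-isovalerate, 5-OH and 7-OH come from a 7-O-benzyl 5,8-hydroquinone, in which 5-OH is hydrogen-bonded to C4=O so that 8-OH is acylated. The hydroquinone comes from the 5,8-dimethoxyflavone by oxidative demethylation and reduction.
- Key disconnection C3–C4: the 3-hydroxyflavanone comes from an aryl/alkyl dialdehyde by a carbene-catalysed crossed benzoin closure, with the O1–C2 ether and the C2 aryl group already in place.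
- The dialdehyde comes from the diol and the diol from an ester aldehyde. The ester aldehyde is made by O1–C2 ether formation between a fully substituted salicylaldehyde and methyl 2-bromo-2-(4-methoxyphenyl)acetate.
- The salicylaldehyde comes from mirror-symmetric 4-(benzyloxy)-2,3,5,6-tetramethoxybenzaldehyde, built on 1,2,4,5-tetramethoxybenzene by two directed lithiations. Rings A and B are bought as arenes, and ring C is the only ring formed.

Key step: step 9

Assumption: the target is achiral, so every intermediate in which C2 or C3 is a stereocentre is carried as a racemate or a diastereomer mixture, and the three starting materials are taken as purchasable.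

Step 1
Reactants: 1 1,2,4,5-tetramethoxybenzene
Product: 4 2,3,5,6-tetramethoxyphenol, via 2,3,5,6-tetramethoxyphenyllithium 2 (not isolated), via dimethyl (2,3,5,6-tetramethoxyphenyl)boronate 3 (not isolated)
Conditions: n-BuLi, Me2NCH2CH2NMe2, THF, 0 °C; B(OMe)3, −78 °C to rt; 30% aq. H2O2, 0 °C to rt
Reagents that add atoms: hydrogen peroxide, OO
Why: Directed ortho-lithiation takes one of the two equivalent ring protons, each flanked by two methoxy groups, and borylation followed by peroxide oxidation (1,2-aryl shift from boron to oxygen) turns C–Li into C–OH, so only one phenol can form.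

Step 2
Reactants: 4 2,3,5,6-tetramethoxyphenol
Product: 5 3-(benzyloxy)-1,2,4,5-tetramethoxybenzene
Conditions: BnBr, K2CO3, DMF, 50 °C
Reagents that add atoms: benzyl bromide, BrCc1ccccc1
Why: Williamson ether synthesis on the only free hydroxyl group marks the future O7 with a group that can later be removed under neutral conditions.

Step 3
Reactants: 5 3-(benzyloxy)-1,2,4,5-tetramethoxybenzene
Product: 7 4-(benzyloxy)-2,3,5,6-tetramethoxybenzaldehyde, via 4-(benzyloxy)-2,3,5,6-tetramethoxyphenyllithium 6 (not isolated)
Conditions: n-BuLi, Me2NCH2CH2NMe2, THF, −20 to 0 °C; DMF, −78 °C to rt; H2O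
Reagents that add atoms: N,N-dimethylformamide, CN(C)C=O
Why: Directed ortho-lithiation removes the only ring proton, which lies between two methoxy groups and is kinetically more acidic than the benzylic CH2 at this temperature, and the aryllithium adds to DMF to give the aldehyde on hydrolysis (formylation of an organolithium).

Step 4
Reactants: 7 4-(benzyloxy)-2,3,5,6-tetramethoxybenzaldehyde
Product: 8 4-(benzyloxy)-2-hydroxy-3,5,6-trimethoxybenzaldehyde
Conditions: MgI2·OEt2 (1.2 equiv), toluene–Et2O, 80 °C; H2O
Reagents that add atoms: none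
Why: In this chelation-controlled ether cleavage, known for 2,6-dimethoxybenzaldehydes, magnesium binds the formyl oxygen and one ortho methoxy oxygen in a six-membered chelate and iodide removes that methyl group by SN2; 7 is mirror-symmetric so either ortho group gives the same phenol, the magnesium phenolate resists a second cleavage, and the unchelated benzyl ether is left alone.

Step 5
Reactants: 9 methyl 2-(4-methoxyphenyl)acetate
Product: 10 methyl 2-bromo-2-(4-methoxyphenyl)acetate (racemic)
Conditions: NBS, 2,2'-azobis(2-methylpropionitrile) (5 mol %), PhCF3, 80 °C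
Reagents that add atoms: N-bromosuccinimide, O=C1CCC(=O)N1Br
Why: Wohl–Ziegler bromination goes through the benzylic radical, which is also stabilised by the ester, and the non-polar medium disfavours ionic bromination of the anisole ring.

Step 6
Reactants: 8 4-(benzyloxy)-2-hydroxy-3,5,6-trimethoxybenzaldehyde; 10 methyl 2-bromo-2-(4-methoxyphenyl)acetate
Product: 11 methyl 2-[3-(benzyloxy)-6-formyl-2,4,5-trimethoxyphenoxy]-2-(4-methoxyphenyl)acetate (racemic)
Conditions: K2CO3, DMF, rt
Reagents that add atoms: none
Why: In a Williamson ether synthesis the phenoxide of 8 displaces the doubly activated (benzylic, α-carbonyl) secondary bromide by SN2 at room temperature, which forms O1–C2 with C2 racemic; 2-formylphenoxy arylacetates of this kind are isolable because their aldol closure needs heat.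

Step 7
Reactants: 11 methyl 2-[3-(benzyloxy)-6-formyl-2,4,5-trimethoxyphenoxy]-2-(4-methoxyphenyl)acetate
Product: 12 2-[3-(benzyloxy)-6-(hydroxymethyl)-2,4,5-trimethoxyphenoxy]-2-(4-methoxyphenyl)ethan-1-ol (racemic)
Conditions: LiAlH4, THF, 0 °C; H2O, aq. NaOH
Reagents that add atoms: none
Why: Hydride reduction takes the ester and the aromatic aldehyde to primary alcohols in one operation, which avoids a selective ester-to-aldehyde reduction beside a free formyl group, and the aryl, benzyl and methyl ethers are inert.

Step 8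
Reactants: 12 2-[3-(benzyloxy)-6-(hydroxymethyl)-2,4,5-trimethoxyphenoxy]-2-(4-methoxyphenyl)ethan-1-ol
Product: 13 4-(benzyloxy)-3,5,6-trimethoxy-2-[1-(4-methoxyphenyl)-2-oxoethoxy]benzaldehyde (racemic)
Conditions: Dess–Martin periodinane (2.5 equiv), NaHCO3, CH2Cl2, 0 °C to rt; used at once
Reagents that add atoms: none
Why: Dess–Martin oxidation converts both primary alcohols into aldehydes under buffered, non-enolising conditions, and the excess of oxidant takes both hydroxyl groups before a seven-membered lactol can build up.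

Step 9
Reactants: 13 4-(benzyloxy)-3,5,6-trimethoxy-2-[1-(4-methoxyphenyl)-2-oxoethoxy]benzaldehyde
Product: 15 7-(benzyloxy)-3-hydroxy-5,6,8-trimethoxy-2-(4-methoxyphenyl)chroman-4-one (racemic cis/trans mixture), via hydroxy-enamine 14 (not isolated)
Conditions: 2-(pentafluorophenyl)-6,7-dihydro-5H-pyrrolo[2,1-c][1,2,4]triazol-2-ium tetrafluoroborate (20 mol %), i-Pr2NEt (20 mol %), toluene (0.01 M), Ar, rt to 40 °C
Reagents that add atoms: none
Why: i-Pr2NEt frees the triazolylidene, which adds to the aromatic formyl carbon (the future C4); proton transfer gives hydroxy-enamine 14, whose nucleophilic carbon attacks the aliphatic formyl carbon (the future C3), and loss of the carbene from the adduct leaves acyloin 15. The closest known reaction is the azolium-catalysed intramolecular crossed benzoin reaction of 2-(2-oxoalkoxy)benzaldehydes to 3-hydroxychroman-4-ones, taken here with an aldehyde as acceptor, as in the known closure of dialdehydes to cyclic acyloins. Ring C closes in the 6-exo-trig mode across the O1–C2 ether made in step 6. C3 is the only new stereocentre and is set relative to C2 by substrate control (chair-like transition state, C2 aryl group pseudo-equatorial, trans favoured and also reachable by enolisation); the outcome is of no consequence because step 10 makes C2 and C3 trigonal. The selectivity that counts is the choice of donor: a hydroxy-enamine raised on the aliphatic formyl carbon would have the O1 aryloxide on the adjacent carbon C2 and could expel it in an internal redox reaction, so the aromatic formyl group has to be the donor, and the substrate favours this because its aliphatic aldehyde is α-branched and carries an α-oxygen, a type known to act as acceptor rather than donor under triazolium catalysis, while ortho-alkoxy groups are known to stabilise the carbene adduct of a benzaldehyde. Cyclisation is favoured over dimerisation by the six-membered transition state and by 0.01 M dilution, and the acidic N-C6F5 salt needs only a weak amine base, which keeps enolisation at C2 and aldol closure to a dihydrobenzofuran slow.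

Step 10
Reactants: 15 7-(benzyloxy)-3-hydroxy-5,6,8-trimethoxy-2-(4-methoxyphenyl)chroman-4-one
Product: 17 7-(benzyloxy)-3-hydroxy-5,6,8-trimethoxy-2-(4-methoxyphenyl)-4H-chromen-4-one, via chromane-3,4-dione 16 (not isolated)
Conditions: Cu(OAc)2 (2.2 equiv), AcOH–H2O (4:1), 80 °C
Reagents that add atoms: none
Why: Oxidation of an acyloin by divalent copper (two one-electron transfers from the enediol) gives dione 16, which enolises at once to the aromatic 4-pyranone of flavonol 17, so both diastereomers of 15 and any tautomeric 4-hydroxychroman-3-one converge on one product.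

Step 11
Reactants: 17 7-(benzyloxy)-3-hydroxy-5,6,8-trimethoxy-2-(4-methoxyphenyl)-4H-chromen-4-one
Product: 18 7-(benzyloxy)-3,5,6,8-tetramethoxy-2-(4-methoxyphenyl)-4H-chromen-4-one
Conditions: MeI, K2CO3, acetone, reflux
Reagents that add atoms: iodomethane, CI
Why: Williamson O-methylation of the acidic 3-OH, the only free hydroxyl group, installs the 3-methoxy group of the target.

Step 12
Reactants: 18 7-(benzyloxy)-3,5,6,8-tetramethoxy-2-(4-methoxyphenyl)-4H-chromen-4-one
Product: 19 7-(benzyloxy)-3,6-dimethoxy-2-(4-methoxyphenyl)-4H-chromene-4,5,8-trione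
Conditions: (NH4)2Ce(NO3)6 (2.5 equiv), MeCN–H2O, 0 °C
Reagents that add atoms: water, O
Why: In this oxidative demethylation tetravalent cerium takes two electrons from ring A, the most electron-rich ring, water adds at C5 and C8 (the only para pair of methoxy-bearing carbons) and two molecules of methanol leave to give the para-quinone, while ring B and the benzyl ether offer no para-dialkoxy pattern and should survive.

Step 13
Reactants: 19 7-(benzyloxy)-3,6-dimethoxy-2-(4-methoxyphenyl)-4H-chromene-4,5,8-trione
Product: 20 7-(benzyloxy)-5,8-dihydroxy-3,6-dimethoxy-2-(4-methoxyphenyl)-4H-chromen-4-one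
Conditions: Na2S2O4, EtOAc–H2O, rt, Ar
Reagents that add atoms: none
Why: Dithionite reduction of a quinone to its hydroquinone is fast in a two-phase system and touches neither the pyranone nor the benzyl ether.

Step 14
Reactants: 20 7-(benzyloxy)-5,8-dihydroxy-3,6-dimethoxy-2-(4-methoxyphenyl)-4H-chromen-4-one; 21 isovaleryl chloride (3-methylbutanoyl chloride, 1.05 equiv)
Product: 22 7-(benzyloxy)-5-hydroxy-3,6-dimethoxy-2-(4-methoxyphenyl)-4-oxo-4H-chromen-8-yl 3-methylbutanoate
Conditions: pyridine, CH2Cl2, 0 °C, Ar
Reagents that add atoms: none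
Why: This is a site-selective O-acylation (nucleophilic acyl substitution): 5-OH is held in a hydrogen bond to the C4 carbonyl and is the least nucleophilic phenol of a flavone, so one equivalent of acid chloride should go to 8-OH.

Step 15
Reactants: 22 7-(benzyloxy)-5-hydroxy-3,6-dimethoxy-2-(4-methoxyphenyl)-4-oxo-4H-chromen-8-yl 3-methylbutanoate
Product: 23 5,7-dihydroxy-3,6-dimethoxy-2-(4-methoxyphenyl)-4-oxo-4H-chromen-8-yl 3-methylbutanoate (5,7,8-trihydroxy-3,6,4'-trimethoxyflavone 8-isovalerate)
Conditions: H2 (1 atm), 10% Pd/C, EtOAc, rt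
Reagents that add atoms: none
Why: Catalytic hydrogenolysis cleaves the benzylic C–O bond under neutral conditions, which spares the aryl ester and the tetrasubstituted C2=C3 bond and gives no base to drive an acyl shift from O8 to O7.

**Compound list**
1 | 1,2,4,5-tetramethoxybenzene | COc1cc(OC)c(OC)cc1OC | starting material
2 | 2,3,5,6-tetramethoxyphenyllithium | [Li]c1c(OC)c(OC)cc(OC)c1OC | intermediate
3 | dimethyl (2,3,5,6-tetramethoxyphenyl)boronate | COB(OC)c1c(OC)c(OC)cc(OC)c1OC | intermediate
4 | 2,3,5,6-tetramethoxyphenol | COc1cc(OC)c(OC)c(O)c1OC | intermediate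
5 | 3-(benzyloxy)-1,2,4,5-tetramethoxybenzene | COc1cc(OC)c(OC)c(OCc2ccccc2)c1OC | intermediate
6 | 4-(benzyloxy)-2,3,5,6-tetramethoxyphenyllithium | [Li]c1c(OC)c(OC)c(OCc2ccccc2)c(OC)c1OC | intermediate
7 | 4-(benzyloxy)-2,3,5,6-tetramethoxybenzaldehyde | COc1c(C=O)c(OC)c(OC)c(OCc2ccccc2)c1OC | intermediate
8 | 4-(benzyloxy)-2-hydroxy-3,5,6-trimethoxybenzaldehyde | COc1c(O)c(C=O)c(OC)c(OC)c1OCc1ccccc1 | intermediate
9 | methyl 2-(4-methoxyphenyl)acetate | COC(=O)Cc1ccc(OC)cc1 | starting material
10 | methyl 2-bromo-2-(4-methoxyphenyl)acetate (racemic) | COC(=O)C(Br)c1ccc(OC)cc1 | intermediate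
11 | methyl 2-[3-(benzyloxy)-6-formyl-2,4,5-trimethoxyphenoxy]-2-(4-methoxyphenyl)acetate (racemic) | COC(=O)C(Oc1c(C=O)c(OC)c(OC)c(OCc2ccccc2)c1OC)c1ccc(OC)cc1 | intermediate
12 | 2-[3-(benzyloxy)-6-(hydroxymethyl)-2,4,5-trimethoxyphenoxy]-2-(4-methoxyphenyl)ethan-1-ol (racemic) | COc1ccc(C(CO)Oc2c(CO)c(OC)c(OC)c(OCc3ccccc3)c2OC)cc1 | intermediate
13 | 4-(benzyloxy)-3,5,6-trimethoxy-2-[1-(4-methoxyphenyl)-2-oxoethoxy]benzaldehyde (racemic) | COc1ccc(C(C=O)Oc2c(C=O)c(OC)c(OC)c(OCc3ccccc3)c2OC)cc1 | intermediate
14 | hydroxy-enamine: 2-{3-(benzyloxy)-6-[hydroxy(2-(pentafluorophenyl)-6,7-dihydro-5H-pyrrolo[2,1-c][1,2,4]triazol-3(2H)-ylidene)methyl]-2,4,5-trimethoxyphenoxy}-2-(4-methoxyphenyl)acetaldehyde (racemic, alkene geometry open) | COc1ccc(C(C=O)Oc2c(C(O)=C3N(c4c(F)c(F)c(F)c(F)c4F)N=C4CCCN34)c(OC)c(OC)c(OCc3ccccc3)c2OC)cc1 | intermediate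
15 | 7-(benzyloxy)-3-hydroxy-5,6,8-trimethoxy-2-(4-methoxyphenyl)chroman-4-one (racemic, cis and trans) | COc1ccc(C2Oc3c(OC)c(OCc4ccccc4)c(OC)c(OC)c3C(=O)C2O)cc1 | intermediate
16 | 7-(benzyloxy)-5,6,8-trimethoxy-2-(4-methoxyphenyl)chromane-3,4-dione (racemic) | COc1ccc(C2Oc3c(OC)c(OCc4ccccc4)c(OC)c(OC)c3C(=O)C2=O)cc1 | intermediate
17 | 7-(benzyloxy)-3-hydroxy-5,6,8-trimethoxy-2-(4-methoxyphenyl)-4H-chromen-4-one | COc1ccc(-c2oc3c(OC)c(OCc4ccccc4)c(OC)c(OC)c3c(=O)c2O)cc1 | intermediate
18 | 7-(benzyloxy)-3,5,6,8-tetramethoxy-2-(4-methoxyphenyl)-4H-chromen-4-one | COc1ccc(-c2oc3c(OC)c(OCc4ccccc4)c(OC)c(OC)c3c(=O)c2OC)cc1 | intermediate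
19 | 7-(benzyloxy)-3,6-dimethoxy-2-(4-methoxyphenyl)-4H-chromene-4,5,8-trione | COc1ccc(cc1)C1=C(OC)C(=O)C2=C(O1)C(=O)C(OCc1ccccc1)=C(OC)C2=O | intermediate
20 | 7-(benzyloxy)-5,8-dihydroxy-3,6-dimethoxy-2-(4-methoxyphenyl)-4H-chromen-4-one | COc1ccc(-c2oc3c(O)c(OCc4ccccc4)c(OC)c(O)c3c(=O)c2OC)cc1 | intermediate
21 | isovaleryl chloride (3-methylbutanoyl chloride) | CC(C)CC(=O)Cl | starting material
22 | 7-(benzyloxy)-5-hydroxy-3,6-dimethoxy-2-(4-methoxyphenyl)-4-oxo-4H-chromen-8-yl 3-methylbutanoate | COc1ccc(-c2oc3c(OC(=O)CC(C)C)c(OCc4ccccc4)c(OC)c(O)c3c(=O)c2OC)cc1 | intermediate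
23 | 5,7-dihydroxy-3,6-dimethoxy-2-(4-methoxyphenyl)-4-oxo-4H-chromen-8-yl 3-methylbutanoate (achiral) | COc1ccc(-c2oc3c(OC(=O)CC(C)C)c(O)c(OC)c(O)c3c(=O)c2OC)cc1 | target

Total step count: 15. Longest linear sequence: 14 steps (steps 1–4 and 6–15); step 5 is a one-step side branch.

**Steps most likely to fail**

1. Step 9.
- What may go wrong: the aromatic formyl group is flanked by two alkoxy groups, so hydroxy-enamine formation there may be slow. It may lose to carbene attack at the aliphatic formyl group followed by expulsion of the O1 aryloxide (internal redox). It may also lose to base-induced enolisation at C2 with aldol closure to a five-membered ring.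
- Fallback: close ring C at O1–C2 by a Baker–Venkataraman sequence, setting out from 5 and coming back at 18.
- 5 is lithiated as in step 3, and 6 is acylated with N,2-dimethoxy-N-methylacetamide to give 1-[4-(benzyloxy)-2,3,5,6-tetramethoxyphenyl]-2-methoxyethan-1-one F1.
- MgI2·OEt2 then cleaves one of the two equivalent ortho methyl ethers to give 1-[4-(benzyloxy)-2-hydroxy-3,5,6-trimethoxyphenyl]-2-methoxyethan-1-one F2.
- 4-Methoxybenzoyl chloride in pyridine gives 3-(benzyloxy)-2,4,5-trimethoxy-6-(methoxyacetyl)phenyl 4-methoxybenzoate F3.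
- KOH in pyridine shifts the aroyl group from oxygen to carbon to give 1-[4-(benzyloxy)-2-hydroxy-3,5,6-trimethoxyphenyl]-2-methoxy-3-(4-methoxyphenyl)propane-1,3-dione F4.
- Cyclodehydration with 4-methylbenzenesulfonic acid in refluxing toluene gives 18, with the 3-methoxy group already in place.

2. Step 8.
- What may go wrong: partial oxidation may be followed by seven-membered lactol formation and over-oxidation to a lactone. The very electron-rich benzylic alcohol may ionise under the acid formed in the oxidation. The α-aryl-α-aryloxy aldehyde may enolise or autoxidise during isolation.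
- Fallback: use partial reduction instead of reduction and re-oxidation, setting out from 11 and coming back at 13.
- HC(OMe)3 and a trace of 4-methylbenzenesulfonic acid in MeOH mask the aromatic aldehyde as methyl 2-[3-(benzyloxy)-6-(dimethoxymethyl)-2,4,5-trimethoxyphenoxy]-2-(4-methoxyphenyl)acetate F5.
- i-Bu2AlH in toluene at −78 °C stops at the chelated aluminium hemiacetal of the α-aryloxy ester and gives, on work-up, 2-[3-(benzyloxy)-6-(dimethoxymethyl)-2,4,5-trimethoxyphenoxy]-2-(4-methoxyphenyl)acetaldehyde F6.
- Pyridinium 4-methylbenzenesulfonate in aqueous acetone hydrolyses the very labile electron-rich aryl acetal to give 13. No benzylic alcohol and no oxidant are involved.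

3. Step 12.
- What may go wrong: the ring A radical cation may lose the benzyl group instead of taking up water at C5 and C8. Alternatively, oxidation may run on to ortho-quinoid or ring-opened material.
- Fallback: oxidise a phenol in a two-electron process instead of taking single electrons from the fully alkylated arene, setting out from 18 and coming back at 19.
- MgI2·OEt2 cleaves the 5-methoxy group through the six-membered chelate with C4=O to give 7-(benzyloxy)-5-hydroxy-3,6,8-trimethoxy-2-(4-methoxyphenyl)-4H-chromen-4-one F7.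
- PhI(OAc)2 in MeCN–H2O then oxidises the 4-methoxyphenol unit (5-OH para to 8-OMe). Water adds at C8 and methanol leaves to give 19.

**Further compounds**
F1 | step 9 | 1-[4-(benzyloxy)-2,3,5,6-tetramethoxyphenyl]-2-methoxyethan-1-one | COCC(=O)c1c(OC)c(OC)c(OCc2ccccc2)c(OC)c1OC
F2 | step 9 | 1-[4-(benzyloxy)-2-hydroxy-3,5,6-trimethoxyphenyl]-2-methoxyethan-1-one | COCC(=O)c1c(O)c(OC)c(OCc2ccccc2)c(OC)c1OC
F3 | step 9 | 3-(benzyloxy)-2,4,5-trimethoxy-6-(methoxyacetyl)phenyl 4-methoxybenzoate | COCC(=O)c1c(OC(=O)c2ccc(OC)cc2)c(OC)c(OCc2ccccc2)c(OC)c1OC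
F4 | step 9 | 1-[4-(benzyloxy)-2-hydroxy-3,5,6-trimethoxyphenyl]-2-methoxy-3-(4-methoxyphenyl)propane-1,3-dione (racemic, enolisable) | COc1ccc(C(=O)C(OC)C(=O)c2c(O)c(OC)c(OCc3ccccc3)c(OC)c2OC)cc1
F5 | step 8 | methyl 2-[3-(benzyloxy)-6-(dimethoxymethyl)-2,4,5-trimethoxyphenoxy]-2-(4-methoxyphenyl)acetate (racemic) | COC(=O)C(Oc1c(C(OC)OC)c(OC)c(OC)c(OCc2ccccc2)c1OC)c1ccc(OC)cc1
F6 | step 8 | 2-[3-(benzyloxy)-6-(dimethoxymethyl)-2,4,5-trimethoxyphenoxy]-2-(4-methoxyphenyl)acetaldehyde (racemic) | COc1ccc(C(C=O)Oc2c(C(OC)OC)c(OC)c(OC)c(OCc3ccccc3)c2OC)cc1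
F7 | step 12 | 7-(benzyloxy)-5-hydroxy-3,6,8-trimethoxy-2-(4-methoxyphenyl)-4H-chromen-4-one | COc1ccc(-c2oc3c(OC)c(OCc4ccccc4)c(OC)c(O)c3c(=O)c2OC)cc1
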